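## The problem

The target **22** is a 14,15-dinorlabdane (labdane numbering throughout; β is the face of the C10 methyl group). It is a trans-fused decalin whose ring A (C1–C5, C10) carries only the C4 gem-dimethyl group. Every carbon of ring B (C5–C10) is substituted: 6α-acetoxy, 7β-hydroxy, 8α-hydroxy/8β-methyl, a 9β-(E)-3-oxobut-1-enyl chain and the angular 10β-methyl. The six stereocentres C5–C10 are contiguous, and only the quaternary C10 cannot be corrected once made, so it must be set in absolute terms. The others can be derived from it: C5 by enolisation towards the trans fusion while C6 is a carbonyl, C9 and C8 by attack anti to the axial C10 methyl, C7 by axial hydride delivery, and C6 by equilibration next to a C7 carbonyl, since all three oxygen substituents end up equatorial. The acetate sits beside a free secondary hydroxyl and can migrate under base; the tertiary C8 hydroxyl is β to C11, so a C11 aldehyde is prone to dehydration and retro-aldol cleavage; the enone tolerates neither hydride nor organometallic reagents. Acetate, aldehyde and enone must therefore appear late and under near-neutral conditions. The feature that opens the key step is the pattern of ring B: oxygen at C6 and C7, methyl at C8 and C10 and carbon at C9 map onto 3-methoxy-2,6-dimethyl-1,4-benzoquinone with C6 and C9 as the carbonyl carbons, and C1–C4 with the gem-dimethyl carbon next to C5 map onto 4-methylpenta-1,3-diene, so that C1–C10 and C4–C5 can be formed in one [4+2] addition.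

## Retrosynthesis

**C11=C12.** The enone double bond of **22** is cut first, giving aldehyde **20** and the stabilised ylide **21**. Bringing the four-carbon chain in earlier would mean carrying a masked enone through all redox steps on ring B. The olefination can be the last step and uses a commercial reagent. **20** is three carbons smaller and already holds all six stereocentres. The forward reaction must be E-selective and neutral enough to spare the acetate and the β-hydroxy aldehyde.

**C7–H and the C11 oxidation level.** Aldehyde **20** is traced back without a skeletal cut to ketone **17**: the aldehyde from primary alcohol **19**, this from benzyl ether **18**, and the 7β-carbinol of **18** from the C7 ketone of **17**. A Δ7 alkene would be the neighbouring choice, but osmylation gives the cis diol and epoxide opening the trans-diaxial one, not the trans-diequatorial diol of the target. The C7 carbonyl is also what makes C6 and C8 adjustable. **17** has one stereocentre fewer and no free secondary hydroxyl for the acetate to migrate to. The forward steps must deliver hydride axially to C7 and oxidise the primary hydroxyl of **19** beside a secondary and a tertiary one.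

**C8–O and C9–H.** Both bonds of **17** are cut together, leading to enone **15**. The neighbouring cuts fail on stereochemistry: methyl addition to a C8 ketone would come from the α face and give the 8β-alcohol, and conjugate addition of C11 to a C9-unsubstituted enone would place the chain axial (9α). **15** lacks two stereocentres and is the direct product of an enone transposition. The forward reaction must add hydrogen to C9 and oxygen to C8 from the α face. Dissolving metal is excluded because the α'-acetoxy and γ-benzyloxy groups would be expelled, which points to a hydrogen-atom-transfer hydroxylation.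

**C6.** The configuration of **15** is traced to its 6β-epimer **14**, and the O-acetyl bond of **14** is cut to give alcohol **13**. A C6 carbonyl in this skeleton can only be reduced from the α face, because the β face is closed by the syn-axial methyls on C4 and C10; the oxygen therefore first appears as the axial 6β-hydroxyl. Substitution with inversion at this hindered centre is unrealistic, whereas equilibration α to the C7 carbonyl is not, and the acetate blocks the ketol transposition open to a free 6-hydroxy-7-ketone. Forward, this asks for acylation of a hindered alcohol and an epimerisation that runs downhill to the equatorial acetate.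

**C9–C11.** Cutting this bond of **13** and returning the carbonyl from C7 to C9 gives vinylogous ester **9** and the one-carbon nucleophile **11**, generated from stannane **10**; adduct **12** is not isolated. The cut uses the methoxy group exactly where the cycloaddition leaves it, and puts C11 on the most hindered ring carbon by attack on a carbonyl rather than on a saturated centre. **9** has no C11 and three stereocentres. The forward reaction needs 1,2-addition to a carbonyl flanked by quaternary C10, then acid-induced transposition. The benzyl ether survives all later steps and leaves by neutral hydrogenolysis.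

**Adjustments to the cycloadduct.** **9** comes from **8** by hydrogenation of C2=C3, **8** from **7** by reduction of the C6 carbonyl, and **7** from cis adduct **6** by epimerisation at C5. The order is fixed: C5 can be epimerised only while C6 is a carbonyl, C6 must be reduced before an organometallic is added, and ring A is best hydrogenated when the only other alkene is the inert vinylogous ester. The methoxy group distinguishes the two carbonyls of **7** by deactivating the one at C9.

**C1–C10 and C4–C5 (key cut).** Opening ring A of **6** gives quinone **4** and diene **5**. Against stepwise annulation onto a ring A or ring B ketone, this joins a nine-carbon and a six-carbon compound in one step into a bicycle holding every ring carbon, all four methyl groups and oxygen at C6, C7 and C9. Both precursors are achiral and flat. The forward reaction must be site-selective for the methyl-bearing double bond of **4**, regioselective (C1 to C10) and enantioselective at C10.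

**Quinone.** **4** is cut at the C–OMe bond to bromoquinone **3**, and **3** at the C–Br bond to commercial **1** (through dibromide **2**). This is simpler than building the methoxyquinone from a phenol and needs only addition–elimination chemistry.

## Roads not taken

**Alternative 1:** Both rings are made at once by cutting C5–C10 and C8–C9. An acyclic triene cyclises by intramolecular Diels–Alder reaction: an E-configured β-methyl acrylimide (C9=C10) adds across a 7-silyloxy diene (C5–C8) to give the trans-fused 7-silyloxy-Δ6-octalin imide A1.
- Merits: C5, C9 and C10 come from one step with the trans fusion in place, so no C5 epimerisation is needed. C11 is present at the carboxyl level, which removes the addition to a hindered ketone. The Δ6 silyl enol ether would take an oxidant from the open α face and give the 6α-oxygen directly, which is better than the reduction–acylation–epimerisation detour of the chosen plan.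
- Weak points: the triene must be assembled linearly with three defined alkene geometries and the quaternary C4 next to the diene. The cyclisation joins a fully substituted dienophile carbon (C10) to a diene terminus (C5) with a quaternary neighbour, and asymmetric catalysis of such a β,β-disubstituted imide is less secure than for simple acrylimides. The C8 stereocentre is spent again when C8 is hydroxylated, which needs enolisation of a C7 ketone towards C8 in competition with C6.
- Comparison: this road is stronger in stereocontrol. The chosen plan sets convergence against it: **6** is reached in three steps from two commercial compounds, with oxygen already on C6, C7 and C9.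

**Alternative 2:** Ring B is annulated onto a ring A ketone by cutting C9–C10 and C5=C6. The chiral imine of racemic 2,2,6-trimethylcyclohexanone A2 reacts through its secondary enamine tautomer at C10 with an ene keto ester at C9. Hydrolysis and aldol condensation of the methyl ketone carbon C6 onto the C5 carbonyl then give ethyl 7-oxodrim-5-en-11-oate A3.
- Merits: C10 rests on a cheap stoichiometric amine and a deracemising Michael reaction with a long record on 2-alkylcyclohexanones. Here it is more secure than the catalytic cycloaddition of the chosen plan, which is an extrapolation. A3 holds C11 at the ester level, and its Δ5-7-ketone would allow the trans fusion to be set by a stereoelectronically controlled reduction.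
- Weak points: A2 is among the most hindered cyclohexanones for imine formation. The acceptor must be attacked at the carbon α to its ester. The aldol closure must occur on a carbonyl flanked by two quaternary carbons. A3 has no oxygen at C6 or C8, so two α-hydroxylations of the C7 ketone, with their regiochemical problems, still lie ahead.
- Comparison: against the weaker precedent of its key step, the chosen plan offers a ring B that leaves the cycloaddition with three oxygenated positions in place and a shorter path to **17**.

**Alternative 3:** The C8–C9 bond is made by a 1,2-shift. A hydrindane α-ketol (tertiary carbinol C7 bearing an acetyl group) rearranges under a chelating Lewis acid: C9 migrates from C7 to the acetyl carbon, the five-membered ring expands to ring B, and 6α-acetoxy-11-benzyloxy-8α-hydroxydriman-7-one A4 results.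
- Merits: A4 is the same compound as **17**, so the endgames are identical. The rearrangement would create the tertiary carbinol, the ketone and the ring size in one thermodynamically driven step, with C5, C9 and C10 taken from the chiral pool. If its precursor were at hand, this would be the shorter and stereochemically safer way to **17**.
- Weak points: a hydrindane with the gem-dimethyl ring, angular methyl, 6-acetoxy group, C9 benzyloxymethyl group and α-hydroxy acetyl unit is not a chiral-pool compound. It would most plausibly come from contracting ring B of a drimane or labdane, so the expansion only restores what was taken apart. Added to this are the choice between migration of C9 and of C6, the dependence of the C8 configuration on chelate geometry, and exposure of the acetate to a Lewis acidic alkoxide.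
- Comparison: the chosen plan needs ten steps to **17** but starts from commodity chemicals and builds the skeleton instead of editing one.

Key step: step 3

## Route

Remarks. (a) α and β denote the faces opposite to and on the side of the C10 methyl group; drimane names are used once C11 is attached. (b) The enantiomer of BINOL used in step 3 is chosen so that the catalyst blocks the quinone face whose shielding gives the 10S adduct **6**.

Step 1
Reactants: 1 2,6-dimethyl-1,4-benzoquinone
Product: 3 3-bromo-2,6-dimethyl-1,4-benzoquinone, via dibromide 2 (not isolated)
Conditions: Br2 (1.05 equiv), AcOH, 20 °C; then NaOAc, 60 °C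
Reagents that add atoms: bromine, BrBr
Why: Electrophilic addition of bromine to one of the two equivalent C=C bonds gives dibromide 2; acetate then removes the acidic C–H next to the carbonyl and the tertiary bromide leaves, restoring the quinone (classical bromination–dehydrobromination of alkylbenzoquinones).

Step 2
Reactants: 3 3-bromo-2,6-dimethyl-1,4-benzoquinone
Product: 4 3-methoxy-2,6-dimethyl-1,4-benzoquinone
Conditions: NaOMe (1.05 equiv), MeOH, 0 °C
Reagents that add atoms: sodium methoxide, [Na+].[O-]C
Why: Addition–elimination of methoxide at the bromine-bearing carbon (vinylogous acyl substitution of a haloquinone); ipso attack is favoured over addition at the free C–H position because bromide is expelled directly.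

Step 3
Reactants: 4 3-methoxy-2,6-dimethyl-1,4-benzoquinone; 5 4-methylpenta-1,3-diene
Product: 6 (4aS,8aR)-2-methoxy-3,4a,8,8-tetramethyl-4a,5,8,8a-tetrahydronaphthalene-1,4-dione (cis adduct; 5β-H, 10β-CH3)
Conditions: TiCl2(OiPr)2 (20 mol%), BINOL (22 mol%; the antipode that gives 10S), 4 Å MS, 5 (5 equiv), CH2Cl2, −30 → 0 °C
Reagents that add atoms: none
Why: Proposed new method: the chiral titanium binaphtholate catalysed Diels–Alder reaction of 2-alkoxybenzoquinones with acyclic dienes is extended to a diene whose reacting terminus carries a cis methyl group; the closest known reactions are that catalysed cycloaddition with unhindered dienes and the SnCl4- or BF3-promoted "ortho" cycloadditions of 5 to conjugated carbonyl dienophiles. Titanium is expected to chelate the C6 carbonyl oxygen and the neighbouring methoxy oxygen of 4, which activates the C5=C10 bond and makes C10, the β-carbon of the bound enone, its most electrophilic carbon, while the methoxy group deactivates its own C7=C8 bond and, as a vinylogous ester, the C9 carbonyl. The unsubstituted terminus of 5 (C1), its most nucleophilic carbon, bonds to C10 ahead of the bonding of the dimethyl terminus (C4) to C5 in a concerted but strongly asynchronous [4+2] addition. Ring A is closed as a cyclohexene by this intermolecular six-membered [4+2] closure, both new bonds forming on the same face of the quinone. C10 is controlled by the catalyst, whose binaphtholate blocks one face of the chelated quinone; C5 follows from C10 through the suprafacial addition (cis fusion) and is corrected in step 4. The step needs site, regio- and face selectivity: the first two are secured by the methoxy group of 4 and the polarisation of 5, the third by the ligand. The cis methyl group of 5 disfavours the s-cis conformer and slows the addition, which is why the diene is used in excess.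

Step 4
Reactants: 6 cis adduct
Product: 7 (4aS,8aS)-2-methoxy-3,4a,8,8-tetramethyl-4a,5,8,8a-tetrahydronaphthalene-1,4-dione (trans; 5α-H, 10β-CH3)
Conditions: NaOMe (0.1 equiv), MeOH, 0 → 23 °C
Reagents that add atoms: none
Why: Reversible enolisation of the C6 ketone towards C5, its only enolisable α-position, equilibrates the ring fusion towards the trans isomer, as in the classical base epimerisation of angular-methyl quinone Diels–Alder adducts; methoxide exchange at C7 is degenerate and C10 is quaternary.

Step 5
Reactants: 7 trans enedione
Product: 8 (4S,4aS,8aS)-4-hydroxy-3-methoxy-2,5,5,8a-tetramethyl-4a,5,8,8a-tetrahydronaphthalen-1(4H)-one (6β-OH)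
Conditions: NaBH4, CeCl3·7H2O, MeOH/CH2Cl2, −78 °C
Reagents that add atoms: none
Why: Luche 1,2-reduction takes place at the C6 carbonyl and not at the C9 carbonyl, which is deactivated as a vinylogous ester and flanked by quaternary C10. Hydride enters from the α face because the β face is screened by the syn-axial methyls on C4 and C10, so the axial 6β-alcohol is expected; any 6α-alcohol would converge on 15 through steps 7–9.

Step 6
Reactants: 8 6β-hydroxy dienone
Product: 9 (4S,4aS,8aS)-4-hydroxy-3-methoxy-2,5,5,8a-tetramethyl-4a,5,6,7,8,8a-hexahydronaphthalen-1(4H)-one (6β-hydroxy-7-methoxy-11-nordrim-7-en-9-one)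
Conditions: H2 (1 atm), Pd/C, EtOAc, 23 °C
Reagents that add atoms: none
Why: Heterogeneous hydrogenation of the cis-disubstituted C2=C3 bond; the tetrasubstituted, donor-substituted C7=C8 bond of the vinylogous ester is inert under these conditions.

Step 7
Reactants: 9 6β-hydroxy vinylogous ester; 10 tributyl[(benzyloxy)methyl]stannane
Product: 13 11-benzyloxy-6β-hydroxydrim-8-en-7-one, via (benzyloxymethyl)lithium 11 (not isolated), via carbinol adduct 12 (not isolated)
Conditions: 10 (3.2 equiv), n-BuLi (3.0 equiv), THF, −78 °C; add 9, −78 → −20 °C; then 1 M HCl, THF, 23 °C
Reagents that add atoms: water, O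
Why: Stork–Danheiser alkylative transposition: tin–lithium exchange gives 11, one equivalent of which deprotonates the C6 hydroxyl before a second adds 1,2 to the C9 carbonyl. Acid ionises the tertiary allylic carbinol of 12, water adds at C7 and methanol is lost, giving the C7 enone with C11 on C9. The C9 configuration of 12 disappears in the enone, so the face of addition is irrelevant.

Step 8
Reactants: 13 11-benzyloxy-6β-hydroxydrim-8-en-7-one
Product: 14 6β-acetoxy-11-benzyloxydrim-8-en-7-one
Conditions: Ac2O, DMAP, Et3N, CH2Cl2, 40 °C
Reagents that add atoms: acetic anhydride, CC(=O)OC(C)=O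
Why: DMAP-catalysed (Steglich-type) acylation acetylates even tertiary and hindered axial alcohols, and the 6β-hydroxyl is the only hydroxyl of 13.

Step 9
Reactants: 14 6β-acetoxy-11-benzyloxydrim-8-en-7-one
Product: 15 6α-acetoxy-11-benzyloxydrim-8-en-7-one
Conditions: DBU, toluene, 60 °C
Reagents that add atoms: none
Why: The C6 hydrogen is α to the C7 carbonyl and further acidified by the acetoxy group. Reversible enolisation moves the acetate from the 6β position, syn-axial to the C4 and C10 methyls, to the equatorial 6α position; this is the thermodynamic epimerisation of an α-acyloxy ketone known for axial 2-acetoxy-3-keto steroids.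

Step 10
Reactants: 15 6α-acetoxy-11-benzyloxydrim-8-en-7-one
Product: 17 6α-acetoxy-11-benzyloxy-8α-hydroxydriman-7-one, via 8α-hydroperoxide 16 (not isolated)
Conditions: Mn(dpm)3 (10 mol%), PhSiH3, O2 (1 atm), iPrOH/CH2Cl2, 0 → 23 °C; then P(OEt)3
Reagents that add atoms: dioxygen, O=O
Why: Mukaiyama-type reductive α-hydroxylation of an enone: a manganese hydride transfers a hydrogen atom to the β-carbon C9, the tertiary α-keto radical at C8 is trapped by O2, and P(OEt)3 reduces hydroperoxide 16. Both the hydrogen atom at C9 and O2 at C8 should enter from the α face, anti to the axial C10 methyl, giving 9α-H (equatorial C11) and 8α-OH. The neutral conditions leave the acetate and benzyl ether untouched.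

Step 11
Reactants: 17 6α-acetoxy-11-benzyloxy-8α-hydroxydriman-7-one
Product: 18 6α-acetoxy-11-benzyloxydrimane-7β,8α-diol
Conditions: NaBH4, CeCl3·7H2O, MeOH, −40 °C; AcOH quench
Reagents that add atoms: none
Why: Hydride adds to the C7 ketone axially from the α face, away from the axial 8β-methyl group, giving the equatorial 7β-alcohol; low temperature, CeCl3 and the acidic quench suppress migration of the neighbouring acetate.

Step 12
Reactants: 18 6α-acetoxy-11-benzyloxydrimane-7β,8α-diol
Product: 19 6α-acetoxydrimane-7β,8α,11-triol
Conditions: H2 (1 atm), Pd(OH)2/C, EtOAc, 23 °C
Reagents that add atoms: none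
Why: Neutral hydrogenolysis of the benzyl ether; no other group in 18 is reducible and the acetate is not exposed to base.

Step 13
Reactants: 19 6α-acetoxydrimane-7β,8α,11-triol
Product: 20 6α-acetoxy-7β,8α-dihydroxydriman-11-al
Conditions: TEMPO (10 mol%), PhI(OAc)2, CH2Cl2, 23 °C
Reagents that add atoms: none
Why: Oxoammonium-mediated oxidation is selective for primary over secondary alcohols and stops at the aldehyde in anhydrous CH2Cl2; trans-diequatorial 1,2-diols are tolerated, as in oxidations of primary hydroxyls of partially protected glycosides.

Step 14
Reactants: 20 6α-acetoxy-7β,8α-dihydroxydriman-11-al; 21 1-(triphenyl-λ5-phosphanylidene)propan-2-one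
Product: 22 (1R,2S,3S,4R,4aS,8aS)-2,3-dihydroxy-3,4a,8,8-tetramethyl-4-[(E)-3-oxobut-1-enyl]decahydronaphthalen-1-yl acetate (6α-acetoxy-7β,8α-dihydroxy-14,15-dinorlabd-11E-en-13-one)
Conditions: 21 (2 equiv), toluene, 80 °C
Reagents that add atoms: none
Why: Wittig reaction of a stabilised ylide, which reacts only with the aldehyde and gives the E enone; the neutral conditions spare the acetate, the β-hydroxy aldehyde and the equatorial (thermodynamically preferred) C9 centre.

## Compound list

1 | 2,6-dimethyl-1,4-benzoquinone | CC1=CC(=O)C=C(C)C1=O | starting material
2 | trans-5,6-dibromo-2,6-dimethylcyclohex-2-ene-1,4-dione (racemic, one enantiomer drawn) | CC1=CC(=O)[C@H](Br)[C@@](C)(Br)C1=O | intermediate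
3 | 3-bromo-2,6-dimethyl-1,4-benzoquinone | CC1=CC(=O)C(Br)=C(C)C1=O | intermediate
4 | 3-methoxy-2,6-dimethyl-1,4-benzoquinone | COC1=C(C)C(=O)C(C)=CC1=O | intermediate
5 | 4-methylpenta-1,3-diene | C=CC=C(C)C | starting material
6 | (4aS,8aR)-2-methoxy-3,4a,8,8-tetramethyl-4a,5,8,8a-tetrahydronaphthalene-1,4-dione (cis adduct) | O=C1C(C)=C(OC)C(=O)[C@@H]2C(C)(C)C=CC[C@@]21C | intermediate
7 | (4aS,8aS)-2-methoxy-3,4a,8,8-tetramethyl-4a,5,8,8a-tetrahydronaphthalene-1,4-dione (trans) | O=C1C(C)=C(OC)C(=O)[C@H]2C(C)(C)C=CC[C@@]21C | intermediate
8 | (4S,4aS,8aS)-4-hydroxy-3-methoxy-2,5,5,8a-tetramethyl-4a,5,8,8a-tetrahydronaphthalen-1(4H)-one | O=C1C(C)=C(OC)[C@@H](O)[C@H]2C(C)(C)C=CC[C@@]21C | intermediate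
9 | (4S,4aS,8aS)-4-hydroxy-3-methoxy-2,5,5,8a-tetramethyl-4a,5,6,7,8,8a-hexahydronaphthalen-1(4H)-one | O=C1C(C)=C(OC)[C@@H](O)[C@H]2C(C)(C)CCC[C@@]21C | intermediate
10 | tributyl[(benzyloxy)methyl]stannane | CCCC[Sn](CCCC)(CCCC)COCc1ccccc1 | starting material
11 | (benzyloxymethyl)lithium | [Li]COCc1ccccc1 | intermediate
12 | 11-benzyloxy-7-methoxydrim-7-ene-6β,9-diol (C9 epimers, formed as the dilithium alkoxide) | OC1(COCc3ccccc3)C(C)=C(OC)[C@@H](O)[C@H]2C(C)(C)CCC[C@@]21C | intermediate
13 | 11-benzyloxy-6β-hydroxydrim-8-en-7-one | C(OCc1ccccc1)C1=C(C)C(=O)[C@@H](O)[C@H]2C(C)(C)CCC[C@@]21C | intermediate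
14 | 6β-acetoxy-11-benzyloxydrim-8-en-7-one | C(OCc1ccccc1)C1=C(C)C(=O)[C@@H](OC(C)=O)[C@H]2C(C)(C)CCC[C@@]21C | intermediate
15 | 6α-acetoxy-11-benzyloxydrim-8-en-7-one | C(OCc1ccccc1)C1=C(C)C(=O)[C@H](OC(C)=O)[C@H]2C(C)(C)CCC[C@@]21C | intermediate
16 | 6α-acetoxy-11-benzyloxy-8α-hydroperoxydriman-7-one | C(OCc1ccccc1)[C@H]1[C@](C)(OO)C(=O)[C@H](OC(C)=O)[C@H]2C(C)(C)CCC[C@@]21C | intermediate
17 | 6α-acetoxy-11-benzyloxy-8α-hydroxydriman-7-one | C(OCc1ccccc1)[C@H]1[C@](C)(O)C(=O)[C@H](OC(C)=O)[C@H]2C(C)(C)CCC[C@@]21C | intermediate
18 | 6α-acetoxy-11-benzyloxydrimane-7β,8α-diol | C(OCc1ccccc1)[C@H]1[C@](C)(O)[C@@H](O)[C@H](OC(C)=O)[C@H]2C(C)(C)CCC[C@@]21C | intermediate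
19 | 6α-acetoxydrimane-7β,8α,11-triol | OC[C@H]1[C@](C)(O)[C@@H](O)[C@H](OC(C)=O)[C@H]2C(C)(C)CCC[C@@]21C | intermediate
20 | 6α-acetoxy-7β,8α-dihydroxydriman-11-al | O=C[C@H]1[C@](C)(O)[C@@H](O)[C@H](OC(C)=O)[C@H]2C(C)(C)CCC[C@@]21C | intermediate
21 | 1-(triphenyl-λ5-phosphanylidene)propan-2-one | CC(=O)C=P(c1ccccc1)(c1ccccc1)c1ccccc1 | starting material
22 | (1R,2S,3S,4R,4aS,8aS)-2,3-dihydroxy-3,4a,8,8-tetramethyl-4-[(E)-3-oxobut-1-enyl]decahydronaphthalen-1-yl acetate | CC(=O)/C=C/[C@H]1[C@](C)(O)[C@@H](O)[C@H](OC(C)=O)[C@H]2C(C)(C)CCC[C@@]21C | target

## Step count and least certain steps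

Total: 14 steps. Longest linear sequence: 14 steps (1 to 22); 5, 10 and 21 are purchased.

**Step 3 (key step).** The cycloaddition may be slow because the cis methyl group of 5 disfavours the s-cis conformer; an uncatalysed or stepwise background reaction would then erode face selectivity, or the polar intermediate could be diverted into [2+2] closure or O-alkylation. Fallback with known chemistry: 4 and 5 are combined under SnCl4 in CH2Cl2 at −78 °C, conditions under which 5 adds to conjugated carbonyl dienophiles with the regiochemistry needed here, without chiral control. This should give 6 as a racemate, that is together with ent-6 F1. Epimerisation as in step 4 gives 7 together with ent-7 F2, and the enantiomers are separated by preparative chromatography on a chiral stationary phase. The fallback sets out from 4 and 5 and returns to the route at 7.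

**Step 4.** Epimerisation may be incomplete, because with a flattened ring B and the gem-dimethyl group beside the C6 carbonyl the cis/trans equilibrium may not lie far enough on the trans side. Fallback: kinetic instead of thermodynamic control. 6 is deprotonated with KN(SiMe3)2 (THF, −78 °C) to the potassium dienolate F3, in which C5 is trigonal, and this is protonated at −78 °C by 2,6-di-tert-butylphenol. The β face of C5 is flanked by the C10 methyl and the β-methyl on C4, so the proton should enter from the α face. The fallback sets out from 6 and returns at 7.

**Step 9.** Epimerisation at C6 may be slow, because the C6 hydrogen of 14 is pseudo-equatorial and poorly aligned with the carbonyl π system; forcing conditions could cause deconjugation of the enone. Fallback: the C6 oxygen is removed and delivered anew from the open face. 14 is deacetoxylated with SmI2 (THF/MeOH, −78 °C) to 11-benzyloxydrim-8-en-7-one F4, and α'-acetoxylation of this enone with Mn(OAc)3 (benzene, reflux) should introduce the acetate from the α face. The fallback sets out from 14 and returns at 15.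

**Step 10.** The tetrasubstituted enone may react sluggishly in hydrogen-atom transfer at the hindered C9, or face selectivity may be insufficient when the C8 radical captures oxygen. Fallback: two ionic steps in place of the radical one. Copper hydride 1,4-hydrosilylation of 15 ([(Ph3P)CuH]6 cat., Me2PhSiH, toluene) gives 6α-acetoxy-11-benzyloxy-7-[dimethyl(phenyl)silyloxy]drim-7-ene F5 with 9α-H. Rubottom oxidation (mCPBA, NaHCO3, CH2Cl2, 0 °C), which epoxidises the enol ether from the α face, gives 6α-acetoxy-11-benzyloxy-8α-[dimethyl(phenyl)silyloxy]driman-7-one F6; dilute HCl in THF removes the silyl group. The fallback sets out from 15 and returns at 17.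

**Step 13.** Chemoselectivity may be lost through competing oxidation of the secondary 7-hydroxyl or glycol cleavage, because the primary hydroxyl is hindered by its neighbours. Fallback: the last steps are reordered so that no secondary hydroxyl is present during the oxidation. 17 is hydrogenolysed (H2, Pd(OH)2/C, EtOAc) to 6α-acetoxy-8α,11-dihydroxydriman-7-one F7, and Dess–Martin oxidation gives 6α-acetoxy-8α-hydroxy-7-oxodriman-11-al F8. The Wittig reaction with 21 gives 6α-acetoxy-8α-hydroxy-14,15-dinorlabd-11E-ene-7,13-dione F9. The C7 ketone is then reduced with NaBH4 in MeOH/CH2Cl2 at −78 °C, where saturated ketones are reduced in preference to conjugated ones and hydride again enters axially. The fallback sets out from 17 and returns at 22.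

## Further compounds

F1 | step 3 | ent-6, (4aR,8aS)-2-methoxy-3,4a,8,8-tetramethyl-4a,5,8,8a-tetrahydronaphthalene-1,4-dione | O=C1C(C)=C(OC)C(=O)[C@H]2C(C)(C)C=CC[C@]21C
F2 | step 3 | ent-7, (4aR,8aR)-2-methoxy-3,4a,8,8-tetramethyl-4a,5,8,8a-tetrahydronaphthalene-1,4-dione | O=C1C(C)=C(OC)C(=O)[C@@H]2C(C)(C)C=CC[C@]21C
F3 | step 4 | potassium dienolate of 6 (C5=C6 enolate, 10S) | [K+].[O-]C1=C2C(C)(C)C=CC[C@]2(C)C(=O)C(C)=C1OC
F4 | step 9 | 11-benzyloxydrim-8-en-7-one | C(OCc1ccccc1)C1=C(C)C(=O)C[C@H]2C(C)(C)CCC[C@@]21C
F5 | step 10 | 6α-acetoxy-11-benzyloxy-7-[dimethyl(phenyl)silyloxy]drim-7-ene | C(OCc1ccccc1)[C@H]1C(C)=C(O[Si](C)(C)c3ccccc3)[C@H](OC(C)=O)[C@H]2C(C)(C)CCC[C@@]21C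
F6 | step 10 | 6α-acetoxy-11-benzyloxy-8α-[dimethyl(phenyl)silyloxy]driman-7-one | C(OCc1ccccc1)[C@H]1[C@](C)(O[Si](C)(C)c3ccccc3)C(=O)[C@H](OC(C)=O)[C@H]2C(C)(C)CCC[C@@]21C
F7 | step 13 | 6α-acetoxy-8α,11-dihydroxydriman-7-one | OC[C@H]1[C@](C)(O)C(=O)[C@H](OC(C)=O)[C@H]2C(C)(C)CCC[C@@]21C
F8 | step 13 | 6α-acetoxy-8α-hydroxy-7-oxodriman-11-al | O=C[C@H]1[C@](C)(O)C(=O)[C@H](OC(C)=O)[C@H]2C(C)(C)CCC[C@@]21C
F9 | step 13 | 6α-acetoxy-8α-hydroxy-14,15-dinorlabd-11E-ene-7,13-dione | CC(=O)/C=C/[C@H]1[C@](C)(O)C(=O)[C@H](OC(C)=O)[C@H]2C(C)(C)CCC[C@@]21C
A1 | alternative 1 | 3-[7-(tert-butyldimethylsilyloxy)drim-6-en-11-oyl]oxazolidin-2-one (trans-fused, 9β-imide) | O=C([C@H]1[C@@H](C)C(O[Si](C)(C)C(C)(C)C)=C[C@H]2C(C)(C)CCC[C@@]21C)N1CCOC1=O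
A2 | alternative 2 | 2,2,6-trimethylcyclohexanone (racemic) | CC1CCCC(C)(C)C1=O
A3 | alternative 2 | ethyl 7-oxodrim-5-en-11-oate (9β-ester) | CCOC(=O)[C@H]1[C@H](C)C(=O)C=C2C(C)(C)CCC[C@@]21C
A4 | alternative 3 | 6α-acetoxy-11-benzyloxy-8α-hydroxydriman-7-one | C(OCc1ccccc1)[C@H]1[C@](C)(O)C(=O)[C@H](OC(C)=O)[C@H]2C(C)(C)CCC[C@@]21C
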